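## The problem

Peruvinide C (21) is a depside: two benzene rings joined only by an aryl ester, with no stereocenter, so the task is one of regiochemistry and chemoselectivity. The acyl carbon of ring B (the 2-hydroxy-4-methoxy-6-propylbenzoate ring) lies between a hydroxyl and a propyl group, so joining the rings by acylating a phenol means forcing a 2,6-disubstituted benzoic acid to react. Ring A is 5-pentylpyrogallol esterified at one of its two outer oxygens. These are equivalent by symmetry, but the central oxygen must be kept out of the esterification, and once free it sits next to the ester and can take over the acyl group under base. On ring B the two oxygens must be told apart: methyl ether at C4, free hydroxyl at C2. The aryl ester is an active ester that does not tolerate alkoxide or hydroxide, and the free catechol is oxidised by air in base, so the last steps must be neutral or acidic. The opening lies in ring B itself: carboxyl at C1, oxygen at C2 and C4, alkyl at C6 is the orsellinate tetraketide pattern. Ring carbons C1 to C6 therefore map onto C2 to C7 of a 3,5,7-trioxodecanoate, and the ring can be closed by an aldol reaction after the ester is already in place.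

## Retrosynthesis

**Protecting-group endgame (21 from 20 from 19).** The catechol of 21 is unmasked from acetonide 20 by aqueous acid, which neither cleaves the hindered ester nor moves it to the neighbouring hydroxyl. Acetonide 20 comes from resorcylate 19 by methylation of O4. Methylating late is preferred to carrying a methyl enol ether through the chain assembly, because the two hydroxyls of 19 differ sharply: the 2-hydroxyl is hydrogen-bonded to the ester carbonyl, the 4-hydroxyl is not. The forward steps must stop at one methyl group and leave the aryl ester alone.

**Ring B (19 from 17).** The bond between the ester-bearing carbon and the propyl-bearing carbon of ring B is cut. This leads to the open-chain aryl 3,5,7-trioxodecanoate 17, in which that bond is the link between C2 and the C7 ketone. The neighbouring cut, the ester C–O bond, would return a 2,6-disubstituted benzoic acid and a phenol, which is the coupling the target makes difficult. With the ring opened instead, the ester in 17 is an ordinary β-keto ester and the crowding arises only as the ring forms. The precursor has no ring B and no regiochemical question, since the positions of both oxygens and of the propyl group are fixed by the chain. The forward reaction must close C2 onto C7 and not C6 onto C1, and the aryloxide must not be expelled by lactonisation on the way.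

**Ester (17 from 15 and 7).** The ester C–O bond of 17 is cut to the phenol 7 and an acylketene 16, which is released by thermolysis of the diketo-dioxinone 15. Capture of a ketene by a phenol needs no coupling reagent and no base, which suits a product that is a sensitive tricarbonyl active ester. In 7 the other two oxygens of ring A are tied up as an acetonide, so only one hydroxyl can react and no acyl migration is possible afterwards. The forward step asks that bimolecular capture outrun intramolecular O-acylation within 16.

**Chain (15 from 11 and 13; 11 from 8 and 9; 13 from 12).** The C3'–C4' bond of the side chain of 15 is cut to the dianion 14 of keto-dioxinone 11 and the N-methoxy-N-methyl amide 13 of butanoic acid, made from butanoyl chloride 12. Compound 11 is cut at its C1'–C2' bond to the dienolate 10 of the commercial dioxinone 8 and acetyl chloride 9. Building the chain two and four carbons at a time from 8 keeps the ketene precursor intact throughout. The amide is chosen over the acid chloride for the second acylation because it acylates a carbanion only once.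

**Ring A (7 from 6 from 5 from 4 from 1 and 2).** The acetonide 7 comes from 5-pentylpyrogallol 6. Because 6 is symmetric, ketalisation of either adjacent pair of hydroxyls gives the same compound. Triol 6 is the demethylation product of 5, whose pentyl chain is traced through alkene 4 to 3,4,5-trimethoxybenzaldehyde 1 and the ylide 3 from butyltriphenylphosphonium bromide 2. The oxygen pattern is bought with 1, so no aromatic substitution chemistry is needed.

## Roads not taken

**Alternative 1: ring A from a cyclobutenone.** With the phenol carbon of ring A as C1, bonds C4–C5 and C1–C6 are cut. In the forward direction a Stille coupling (zerovalent palladium catalyst such as Pd(PPh3)4) joins 4-chloro-2,3-diisopropoxycyclobut-2-en-1-one A2 to tributyl(hept-1-en-2-yl)stannane A3. Thermal four-electron ring opening and six-electron closure then give 2,3-diisopropoxy-5-pentylphenol A1.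
- Merits: the free hydroxyl of A1 is exactly the ester oxygen, the other two oxygens are robust ethers, and no air-sensitive triol such as 6 is ever handled. In these respects it is better than the chosen ring A sequence.
- Weak points: it spends its key step on the easy ring. The symmetry of 6 already makes differentiation a one-step matter (7). A2 and A3 each need several steps and stoichiometric tin. The isopropyl ethers would have to be removed at the end with a boron trihalide in the presence of the ester.
- Comparison: it does not address ring B or the hindered ester at all. A1 could at best replace 7 as the ketene trap, at a higher step count than the four routine steps from 1.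

**Alternative 2: benzannulation of ring B on the ester (Danheiser type).** Ring B bonds C1–C2, C3–C4 and C4–C5 are cut. Irradiation of the diazo keto ester 2,2-dimethyl-6-pentyl-1,3-benzodioxol-4-yl 2-diazo-4-methylidene-3-oxoheptanoate A5 in the presence of ethoxyethyne A6 triggers a Wolff rearrangement, a [2+2] addition, a four-electron ring opening and a six-electron closure. The product is 2,2-dimethyl-6-pentyl-1,3-benzodioxol-4-yl 2-ethoxy-4-hydroxy-6-propylbenzoate A4.
- Merits: like the chosen plan it forms the ring with the ester already present, and it does so without any base. The aryl ester is never exposed to enolate chemistry and cannot be lost by lactonisation. In that respect it is safer than the aldol route.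
- Weak points: A5 is an α-methylene β-keto ester, prone to conjugate addition and polymerisation, and must take a diazo transfer. A6 is volatile and costly. A4 carries its oxygens the wrong way round (ether at C2, hydroxyl at C4), so it needs methylation at O4 and then chelation-controlled cleavage of the 2-ethyl ether by a boron trihalide, which also threatens the acetonide.
- Comparison: the chosen plan offers a precursor assembled from 8 by two enolate acylations, and an oxygen pattern that needs only one selective methylation.

**Alternative 3: [4+2] cycloaddition onto an aryl hexynoate.** Ring B bonds C1–C2 and C5–C6 are cut. 1,3-Dimethoxy-1-(trimethylsilyloxy)buta-1,3-diene A8 adds to 2,2-dimethyl-6-pentyl-1,3-benzodioxol-4-yl hex-2-ynoate A9, made from 7 and the unhindered hex-2-ynoic acid A10. Loss of methanol and desilylation give 2,2-dimethyl-6-pentyl-1,3-benzodioxol-4-yl 2-hydroxy-4-methoxy-6-propylbenzoate A7, which is identical with 20.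
- Merits: this is the shortest road, several steps fewer overall. It delivers the methyl ether and the free hydroxyl in their correct places, so the selective methylation disappears. Its ring formation is also base-free. On step count and on oxygen differentiation it is better than the chosen plan.
- Weak points: a β-alkyl alkynoate with a single activating group is a poor dienophile. The ketene-acetal diene A8 is thermally and hydrolytically fragile and tends to decompose at the temperatures such a partner needs. The aromatisation can lose either methanol or silanol. A9 is an active ester and a Michael acceptor.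
- Comparison: the chosen plan offers a ring closure that is intramolecular, runs at room temperature and is of a well-established type for triketo esters. Its weakness is confined to one competing pathway that the choice of base can address.

Key step: step 9

Remark on the chemistry: the polycarbonyl compounds 11, 15 and 17 are drawn as keto tautomers although they exist largely as enols; alkene 4 is drawn as its major Z isomer, and the minor E isomer is carried along because step 2 removes the double bond.

## Route

**Step 1**
Reactants: 1 3,4,5-trimethoxybenzaldehyde; 2 butyltriphenylphosphonium bromide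
Product: 4 (Z)-1,2,3-trimethoxy-5-(pent-1-en-1-yl)benzene, via butylidenetriphenylphosphorane 3 (not isolated)
Conditions: 2, KOtBu, THF, 0 °C; then 1, 0 °C → rt
Reagents that add atoms: none
Why: Wittig olefination of an aromatic aldehyde by a non-stabilised ylide is reliable; the alkene geometry is irrelevant because the double bond is hydrogenated next.

**Step 2**
Reactants: 4 (Z)-1,2,3-trimethoxy-5-(pent-1-en-1-yl)benzene
Product: 5 1,2,3-trimethoxy-5-pentylbenzene
Conditions: H2 (1 atm), 10% Pd/C, EtOAc, rt
Reagents that add atoms: none
Why: Catalytic hydrogenation of a styrene-type double bond is fast at room temperature and leaves aryl methyl ethers untouched.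

**Step 3**
Reactants: 5 1,2,3-trimethoxy-5-pentylbenzene
Product: 6 5-pentylbenzene-1,2,3-triol
Conditions: BBr3, CH2Cl2, −78 °C → rt, argon; then H2O, 0 °C
Reagents that add atoms: none
Why: BBr3 demethylation of aryl methyl ethers (bromide attacks the methyl group of the boron-complexed ether) should remove all three methyl groups and leave the alkyl chain alone; the air-sensitive triol is taken on without delay.

**Step 4**
Reactants: 6 5-pentylbenzene-1,2,3-triol
Product: 7 2,2-dimethyl-6-pentyl-1,3-benzodioxol-4-ol
Conditions: 2,2-dimethoxypropane, TsOH·H2O (cat.), toluene, reflux, Soxhlet with 4 Å molecular sieves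
Reagents that add atoms: 2,2-dimethoxypropane, COC(C)(C)OC
Why: Acid-catalysed transketalisation ties two adjacent hydroxyls into the five-membered ketal; since 6 is symmetric both possible ketals are the same compound, and the third hydroxyl cannot take part and stays free.

**Step 5**
Reactants: 8 2,2,6-trimethyl-4H-1,3-dioxin-4-one; 9 acetyl chloride
Product: 11 2,2-dimethyl-6-(2-oxopropyl)-4H-1,3-dioxin-4-one, via lithium 2,2-dimethyl-6-methylidene-6H-1,3-dioxin-4-olate 10 (not isolated)
Conditions: LiN(SiMe3)2, THF, −78 °C; then 9 (0.5 equiv), −78 → −20 °C; aq. NH4Cl
Reagents that add atoms: none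
Why: Kinetic deprotonation of the 6-methyl group gives the vinylogous ester enolate, which is C-acylated at its terminal carbon (crossed Claisen-type acylation); 8 is used in twofold excess because the more acidic product takes up a second equivalent of enolate.

**Step 6**
Reactants: 12 butanoyl chloride
Product: 13 N-methoxy-N-methylbutanamide
Conditions: MeNH(OMe)·HCl, K2CO3, CH2Cl2/H2O, 0 °C → rt
Reagents that add atoms: N,O-dimethylhydroxylamine hydrochloride, CNOC.Cl
Why: Schotten–Baumann acylation of the hydroxylamine is routine; the N-methoxy-N-methyl amide is made because it acylates a carbanion only once.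

**Step 7**
Reactants: 11 2,2-dimethyl-6-(2-oxopropyl)-4H-1,3-dioxin-4-one; 13 N-methoxy-N-methylbutanamide
Product: 15 6-(2,4-dioxoheptyl)-2,2-dimethyl-4H-1,3-dioxin-4-one, via dilithium dienolate dianion 14 (not isolated)
Conditions: LiN(iPr)2 (2.2 equiv), THF, −78 → −40 °C; then 13, −78 → −20 °C; 1 M HCl, 0 °C
Reagents that add atoms: none
Why: The second deprotonation takes place at the terminal methyl group, and this more reactive carbon of the dianion attacks the amide (crossed Claisen acylation of a 1,3-dicarbonyl dianion); N-methoxy-N-methyl amides release the ketone only on acidic quench, which prevents double acylation.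

**Step 8**
Reactants: 15 6-(2,4-dioxoheptyl)-2,2-dimethyl-4H-1,3-dioxin-4-one; 7 2,2-dimethyl-6-pentyl-1,3-benzodioxol-4-ol
Product: 17 2,2-dimethyl-6-pentyl-1,3-benzodioxol-4-yl 3,5,7-trioxodecanoate, via acylketene dec-1-ene-1,3,5,7-tetrone 16 (not isolated)
Conditions: 7 (1.2 equiv), toluene, 110 °C, slow addition of 15; evaporate, use crude
Reagents that add atoms: none
Why: Retro-[4+2] fragmentation of the dioxinone expels acetone and the phenol adds to the ketene carbon to give the aryl β-keto ester (acylketene capture); slow addition of 15 to an excess of 7 keeps bimolecular capture ahead of intramolecular O-acylation, and the acetonide is inert to neutral thermolysis.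

**Step 9**
Reactants: 17 2,2-dimethyl-6-pentyl-1,3-benzodioxol-4-yl 3,5,7-trioxodecanoate
Product: 19 2,2-dimethyl-6-pentyl-1,3-benzodioxol-4-yl 2,4-dihydroxy-6-propylbenzoate, via cyclic aldol adduct 18 (not isolated)
Conditions: Et3N (3 equiv), CH2Cl2, 0 °C → rt; then 1 M aq. HCl wash
Reagents that add atoms: none
Why: Triethylamine reversibly enolises the chain, and the C2 enolate, flanked by the aryl ester and the C3 ketone, adds to the C7 ketone to give the β-hydroxy ketone 18. The closure is a 6-(enolendo)-exo-trig aldol, allowed by Baldwin's rules, and it forms the bond between the ester-bearing and the propyl-bearing carbon of ring B. E1cB loss of water from 18 and enolisation of the C3 and C5 carbonyls then give the resorcylate, and the gain of aromaticity makes the sequence irreversible. The closest known reaction type is the biomimetic aldol aromatisation of alkyl 3,5,7-triketo esters from diketo-dioxinones under amine or carbonate base. No stereocenter is created in 19, and the two transient ones of 18 are erased on dehydration. The step needs the C2-to-C7 aldol to win over Claisen closure of C6 onto C1 and over lactonisation of the C5 enol oxygen onto C1 with expulsion of the aryloxide. A ketone is a better acceptor than an ester, and an aprotic, non-nucleophilic amine offers neither an alkoxide for transesterification nor the strongly basic, metal-templated conditions that Claisen closure requires. The dilute acid wash completes the dehydration and removes the amine without cleaving the acetonide.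

**Step 10**
Reactants: 19 2,2-dimethyl-6-pentyl-1,3-benzodioxol-4-yl 2,4-dihydroxy-6-propylbenzoate
Product: 20 2,2-dimethyl-6-pentyl-1,3-benzodioxol-4-yl 2-hydroxy-4-methoxy-6-propylbenzoate
Conditions: MeI (1.1 equiv), K2CO3 (1.1 equiv), acetone, rt
Reagents that add atoms: iodomethane, CI
Why: Williamson methylation; the 4-hydroxyl, para to the ester and not hydrogen-bonded, is the more acidic and more nucleophilic phenol, whereas the 2-hydroxyl is chelated to the ester carbonyl, as is standard for orsellinate-type esters. Ring A has no free hydroxyl, so the acyl group cannot migrate.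

**Step 11**
Reactants: 20 2,2-dimethyl-6-pentyl-1,3-benzodioxol-4-yl 2-hydroxy-4-methoxy-6-propylbenzoate
Product: 21 Peruvinide C (2,3-dihydroxy-5-pentylphenyl 2-hydroxy-4-methoxy-6-propylbenzoate)
Conditions: TFA/H2O (9:1), CH2Cl2, 0 °C → rt
Reagents that add atoms: none
Why: Acid hydrolysis of a catechol isopropylidene ketal; the hindered, electron-rich aryl benzoate is slow to hydrolyse in acid, and acid, unlike base, does not promote acyl migration to the newly freed neighbouring hydroxyl.

## Compound list

1 | 3,4,5-trimethoxybenzaldehyde | COc1cc(C=O)cc(OC)c1OC | starting material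
2 | butyltriphenylphosphonium bromide | CCCC[P+](c1ccccc1)(c1ccccc1)c1ccccc1.[Br-] | starting material
3 | butylidenetriphenylphosphorane (not isolated) | CCCC=P(c1ccccc1)(c1ccccc1)c1ccccc1 | intermediate
4 | (Z)-1,2,3-trimethoxy-5-(pent-1-en-1-yl)benzene (major isomer; E isomer carried along) | CCC/C=C\c1cc(OC)c(OC)c(OC)c1 | intermediate
5 | 1,2,3-trimethoxy-5-pentylbenzene | CCCCCc1cc(OC)c(OC)c(OC)c1 | intermediate
6 | 5-pentylbenzene-1,2,3-triol | CCCCCc1cc(O)c(O)c(O)c1 | intermediate
7 | 2,2-dimethyl-6-pentyl-1,3-benzodioxol-4-ol | CCCCCc1cc(O)c2OC(C)(C)Oc2c1 | intermediate
8 | 2,2,6-trimethyl-4H-1,3-dioxin-4-one | CC1=CC(=O)OC(C)(C)O1 | starting material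
9 | acetyl chloride | CC(=O)Cl | starting material
10 | lithium 2,2-dimethyl-6-methylidene-6H-1,3-dioxin-4-olate (not isolated) | [Li+].[O-]C1=CC(=C)OC(C)(C)O1 | intermediate
11 | 2,2-dimethyl-6-(2-oxopropyl)-4H-1,3-dioxin-4-one | CC(=O)CC1=CC(=O)OC(C)(C)O1 | intermediate
12 | butanoyl chloride | CCCC(=O)Cl | starting material
13 | N-methoxy-N-methylbutanamide | CCCC(=O)N(C)OC | intermediate
14 | dilithium 2,2-dimethyl-6-(2-oxidoprop-2-en-1-ylidene)-6H-1,3-dioxin-4-olate, the dianion of 11 (not isolated) | [Li+].[Li+].C=C([O-])C=C1C=C([O-])OC(C)(C)O1 | intermediate
15 | 6-(2,4-dioxoheptyl)-2,2-dimethyl-4H-1,3-dioxin-4-one | CCCC(=O)CC(=O)CC1=CC(=O)OC(C)(C)O1 | intermediate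
16 | dec-1-ene-1,3,5,7-tetrone, the acylketene (not isolated) | CCCC(=O)CC(=O)CC(=O)C=C=O | intermediate
17 | 2,2-dimethyl-6-pentyl-1,3-benzodioxol-4-yl 3,5,7-trioxodecanoate | CCCC(=O)CC(=O)CC(=O)CC(=O)Oc1cc(CCCCC)cc2OC(C)(C)Oc12 | intermediate
18 | 2,2-dimethyl-6-pentyl-1,3-benzodioxol-4-yl 2-hydroxy-4,6-dioxo-2-propylcyclohexane-1-carboxylate, mixture of diastereomers and tautomers (not isolated) | CCCC1(O)CC(=O)CC(=O)C1C(=O)Oc1cc(CCCCC)cc2OC(C)(C)Oc12 | intermediate
19 | 2,2-dimethyl-6-pentyl-1,3-benzodioxol-4-yl 2,4-dihydroxy-6-propylbenzoate | CCCc1cc(O)cc(O)c1C(=O)Oc1cc(CCCCC)cc2OC(C)(C)Oc12 | intermediate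
20 | 2,2-dimethyl-6-pentyl-1,3-benzodioxol-4-yl 2-hydroxy-4-methoxy-6-propylbenzoate | CCCc1cc(OC)cc(O)c1C(=O)Oc1cc(CCCCC)cc2OC(C)(C)Oc12 | intermediate
21 | Peruvinide C, 2,3-dihydroxy-5-pentylphenyl 2-hydroxy-4-methoxy-6-propylbenzoate (no stereocenters) | CCCCCc1cc(O)c(O)c(OC(=O)c2c(O)cc(OC)cc2CCC)c1 | target

## Step count and risks

Total step count: 11. Longest linear sequence: 8 steps (steps 1 to 4, then 8 to 11, from 1). The ring B branch contributes steps 5 to 7.

**Step 9 (key step).** The most likely failure is lactonisation of the C5 enol oxygen onto the ester carbon with expulsion of the ring A phenoxide, in competition with the aldol. An aryl ester is a better acyl donor than the alkyl esters on which this aromatisation is established. Fallback: the order of ring closure and ester formation is reversed, setting out from 15 and rejoining the route at 20. Triethylamine in CH2Cl2 should close 15 itself to 7-hydroxy-2,2-dimethyl-5-propyl-4H-1,3-benzodioxin-4-one F1, in which no leaving group is available. Methylation with MeI and K2CO3 gives 7-methoxy-2,2-dimethyl-5-propyl-4H-1,3-benzodioxin-4-one F2. KOH in aqueous DMSO opens this to 2-hydroxy-4-methoxy-6-propylbenzoic acid F3. The acid is then esterified with 7 by trifluoroacetic anhydride in toluene, the classical depside coupling, to give 20. This accepts the hindered acylation that the main route avoids.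

**Step 8.** Ring closure of the acylketene through its own enol oxygen may outrun capture by the phenol, which is a weaker nucleophile than the aliphatic alcohols usually used and carries an ortho substituent. Fallback: capture and aryl transfer are separated, setting out from 15 and returning at 17. Thermolysis of 15 with an excess of cheap 2-methylpropane-2-thiol gives S-tert-butyl 3,5,7-trioxodecanethioate F4. AgO2CCF3 in THF at room temperature then activates the thioester in the presence of 7 and transfers the acyl group to the phenol.

**Step 7.** Proton transfer from the amide or from the product to the dianion, together with O-acylation, may hold conversion low. Fallback: the Claisen acylation is replaced by an aldol and an oxidation, setting out from 11 and returning at 15. The dianion 14 adds cleanly to butanal to give racemic 6-(4-hydroxy-2-oxoheptyl)-2,2-dimethyl-4H-1,3-dioxin-4-one F5. Dess–Martin periodinane then oxidises the β-hydroxy ketone to the diketone 15.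

**Step 10.** A second methylation at the chelated 2-hydroxyl or carbonate-induced cleavage of the aryl ester may erode the yield. Fallback: from 19 to 20 by a Mitsunobu etherification (MeOH, PPh3, diisopropyl azodicarboxylate, THF). This delivers the methyl group from an alkoxyphosphonium ion to the more acidic, non-chelated phenol without generating a free phenoxide. No new compound arises.

**Step 11.** Ketal hydrolysis may be incomplete under conditions mild enough for the ester, or forcing the acid may bring ester hydrolysis or acyl migration. Fallback: the catechol is protected as a ketal that is removed by hydrogenolysis, setting out from 6 and coming back at 21. Heating 6 with dichlorodiphenylmethane gives 6-pentyl-2,2-diphenyl-1,3-benzodioxol-4-ol F6. Capture of the ketene from 15 gives 6-pentyl-2,2-diphenyl-1,3-benzodioxol-4-yl 3,5,7-trioxodecanoate F7. The same amine-mediated aldol aromatisation gives 6-pentyl-2,2-diphenyl-1,3-benzodioxol-4-yl 2,4-dihydroxy-6-propylbenzoate F8. Methylation gives 6-pentyl-2,2-diphenyl-1,3-benzodioxol-4-yl 2-hydroxy-4-methoxy-6-propylbenzoate F9. Hydrogenolysis (H2, 10% Pd/C, THF) under neutral conditions then releases 21.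

## Further compounds

F1 | step 9 | 7-hydroxy-2,2-dimethyl-5-propyl-4H-1,3-benzodioxin-4-one | CCCc1cc(O)cc2OC(C)(C)OC(=O)c12
F2 | step 9 | 7-methoxy-2,2-dimethyl-5-propyl-4H-1,3-benzodioxin-4-one | CCCc1cc(OC)cc2OC(C)(C)OC(=O)c12
F3 | step 9 | 2-hydroxy-4-methoxy-6-propylbenzoic acid | CCCc1cc(OC)cc(O)c1C(=O)O
F4 | step 8 | S-tert-butyl 3,5,7-trioxodecanethioate | CCCC(=O)CC(=O)CC(=O)CC(=O)SC(C)(C)C
F5 | step 7 | 6-(4-hydroxy-2-oxoheptyl)-2,2-dimethyl-4H-1,3-dioxin-4-one (racemic) | CCCC(O)CC(=O)CC1=CC(=O)OC(C)(C)O1
F0 | step 10 | none | none
F6 | step 11 | 6-pentyl-2,2-diphenyl-1,3-benzodioxol-4-ol | CCCCCc1cc(O)c2OC(c3ccccc3)(c3ccccc3)Oc2c1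
F7 | step 11 | 6-pentyl-2,2-diphenyl-1,3-benzodioxol-4-yl 3,5,7-trioxodecanoate | CCCC(=O)CC(=O)CC(=O)CC(=O)Oc1cc(CCCCC)cc2OC(c3ccccc3)(c3ccccc3)Oc12
F8 | step 11 | 6-pentyl-2,2-diphenyl-1,3-benzodioxol-4-yl 2,4-dihydroxy-6-propylbenzoate | CCCc1cc(O)cc(O)c1C(=O)Oc1cc(CCCCC)cc2OC(c3ccccc3)(c3ccccc3)Oc12
F9 | step 11 | 6-pentyl-2,2-diphenyl-1,3-benzodioxol-4-yl 2-hydroxy-4-methoxy-6-propylbenzoate | CCCc1cc(OC)cc(O)c1C(=O)Oc1cc(CCCCC)cc2OC(c3ccccc3)(c3ccccc3)Oc12
A1 | alternative 1 | 2,3-diisopropoxy-5-pentylphenol | CCCCCc1cc(O)c(OC(C)C)c(OC(C)C)c1
A2 | alternative 1 | 4-chloro-2,3-diisopropoxycyclobut-2-en-1-one | CC(C)OC1=C(OC(C)C)C(=O)C1Cl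
A3 | alternative 1 | tributyl(hept-1-en-2-yl)stannane | CCCCCC(=C)[Sn](CCCC)(CCCC)CCCC
A4 | alternative 2 | 2,2-dimethyl-6-pentyl-1,3-benzodioxol-4-yl 2-ethoxy-4-hydroxy-6-propylbenzoate | CCCc1cc(O)cc(OCC)c1C(=O)Oc1cc(CCCCC)cc2OC(C)(C)Oc12
A5 | alternative 2 | 2,2-dimethyl-6-pentyl-1,3-benzodioxol-4-yl 2-diazo-4-methylidene-3-oxoheptanoate | CCCC(=C)C(=O)C(=[N+]=[N-])C(=O)Oc1cc(CCCCC)cc2OC(C)(C)Oc12
A6 | alternative 2 | ethoxyethyne | CCOC#C
A7 | alternative 3 | 2,2-dimethyl-6-pentyl-1,3-benzodioxol-4-yl 2-hydroxy-4-methoxy-6-propylbenzoate | CCCc1cc(OC)cc(O)c1C(=O)Oc1cc(CCCCC)cc2OC(C)(C)Oc12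
A8 | alternative 3 | 1,3-dimethoxy-1-(trimethylsilyloxy)buta-1,3-diene | COC(=C)C=C(OC)O[Si](C)(C)C
A9 | alternative 3 | 2,2-dimethyl-6-pentyl-1,3-benzodioxol-4-yl hex-2-ynoate | CCCC#CC(=O)Oc1cc(CCCCC)cc2OC(C)(C)Oc12
A10 | alternative 3 | hex-2-ynoic acid | CCCC#CC(=O)O
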